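J is counted only at the end of this flask, and I took it to form only while Z is about.

| setting | theta | eta | flask |
|---|---|---|---|
| E | 0.20 M | 0.20 M | 0.20 M |
| L | 20 mM (held) | 20 mM (held) | 20 mM (held) |
| Q | 0.13 M | 0.30 M | 0.200 M |
| remark | run made earlier | run made earlier |  |
| time |  |  | 5.0 h |

- theta (time / h: J / %): 1.33: 22.3; 2.50: 32.4; 4.00: 37.3; 5.00: 38.6
- eta (time / h: J / %): 0.667: 8.6; 2.00: 11.0; 3.00: 9.9; 5.00: 11.0

(standard deviation of a reading: 0.5 percentage points)

- given per volume of solution although it is solid: E
- at the start none of G is dissolved
- steps that have been proposed: L <-> G; Z + G -> J; G -> X; Z + Q -> D; E <-> Z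
- at the start none of E is in solution

- north: doubling the dissolution coefficient of E, all else as stated
- south-east: doubling the transfer coefficient of L, all else as stated
- north-east: doubling the saturation concentration of L, all else as stated
- south: doubling the solubility of E, all else as stated

1. amount of J at 5.0 h, in percent of the E charged
2. the change that raises the amount of J at 5.0 h, in percent of the E charged most ("none" if none brings more than 2 percentage points) (north / south-east / north-east / south / none)
3. amount of J at 5.0 h, in percent of the E charged, after north

1. Fastest rung: in the eta run J read 11.0 % at 2.00 h and 11.0 % at 5.00 h, so with 0.30 M of Q it had stopped by 2.00 h.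

2. Next rung: in the theta run, with 0.13 M of Q, J gained 1.3 percentage points between 4.00 h and 5.00 h, so it was slowing towards a stop. This flask holds more Q, so I read its 5.0 h value as an end state.

3. Last rung, the count: Z goes with G to J or with Q to D, and [Z] cancels in the ratio of these two rates. Taking [G] as steady, dJ/dD = a/[Q]. Each D costs one Q, so [J] = a ln([Q] charged/[Q] end).

4. Taking the E as all passed through Z, [Q] end = [Q] charged − [E] charged + [J]. The eta run gave 0.0245 M. The theta run gave 0.0267 M, which is rough because its J was still climbing. I carried their mean, 0.0256 M, as a, the J won per e-fold fall of [Q], which is a selectivity factor times [G].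

5. In this flask Q and E are charged equally, so [Q] end = [J]. Trying [J] = 0.0400 M returned 0.0411 M, and their midpoint is 20.3 % of the E.

6. North and south speed the passage of E into Z, so more of the Z meets a [G] that is still climbing and a falls somewhat; I therefore put the figure after north no higher than 20.3 %. North-east doubles the [G] ceiling and so a, and I chose it.

The forecast said 20 %, north-east and 19.5 %, holding that “Doubling saturation of L doubles G”.

The flask gave 20.5 %, and north-east as best with 9 points gained, against 3.2 points for south-east; after north it gave 20.3 %.

    L ⇌ G, rate k1*(csat - [G]) (kL = 0.0796 min⁻¹)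
    Z + G → J (k = 0.711 M⁻¹ min⁻¹)
    G → X (k = 0.00443 min⁻¹)
    Z + Q → D (k = 0.306 M⁻¹ min⁻¹)
    E ⇌ Z, rate k5*(cs5 - [Z]) while solid is left; crystals form when [Z] > cs5 (solubility = 0.110 M, k = 0.647 min⁻¹)

This flask had come to rest in J by 5.00 h, with Z at 0.0270 % of the E. My a, set on the simulated 21 % of Q left, returns 20.3 %. On the neighbour with 0.12 M of E and 49 % of Q left, it returns 15.2 %, where that flask gave 14.6 %. Ten times the time moves little in this flask: at 50.0 h J stood at 20.5 % and Q at 20.5 % of its charge, while X had climbed from 0.0220 M to 0.249 M.

(The runs were generated by integration on assumed constants, and the scatter is random.)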